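## Structural features

Preuroporphyrinogen (35) is a linear tetrapyrrole: four 1H-pyrrole rings A to D joined α-carbon to α-carbon by three CH2 bridges. Every ring carries an acetic acid arm and a propionic acid arm on its two β-carbons in the same order, so that the α-carbon facing ring A is always next to the acetate and the α-carbon facing ring D next to the propionate. The two chain ends differ: the outer α-carbon of ring A (next to its acetate) bears CH2OH, and the outer α-carbon of ring D (next to its propionate) is a free CH. The target has no stereocentre; the route passes through compounds whose only stereocentres are C2 and C5 of the future ring A, separated by nitrogen, and both become sp2 at the end. The fragile groups are the 2-(hydroxymethyl)pyrrole of ring A, which near neutral pH ionises to an azafulvene that is trapped by the free α-carbon of ring D, the pyrrolylmethane bridges, which exchange in acid, and the electron-rich α-free rings, which oxidise in air. The real difficulty is that the hydroxymethyl pyrrole and the free end of ring D may coexist only in strong base, which bars the usual acid chemistry of pyrroles from the last steps, while the order of eight side chains over four near-identical rings must be kept. The key step exploits the C(β)–C(β) bond of ring A that carries both arms: drawn as an N-sulfonyl 3-pyrroline this bond is a tetrasubstituted C3=C4 olefin, C2 (bearing CH2OH) and C5 (bearing the CH2 to ring B) are sp3 and inert, and the nitrogen holds a leaving group, so ring A can be closed between C3 and C4 by metathesis and made aromatic by base alone.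

## Logic of the disconnections

35 from 34: the bonds cut are the N–S bond of ring A and one C–H bond at C2 or C5. Cutting here puts the first appearance of a pyrrole bearing CH2OH into the last step and into strong base. The gain is that in every earlier compound that carbon is sp3 and the molecule behaves as an ordinary sulfonamide. The demand is an elimination that runs on a polyanion and leaves the C–CH2OH bond alone.

34 from 33, and 33 from 32: eight ester C–O bonds and one O–Si bond. Methyl esters keep 10 to 33 neutral and chromatographable, and the silyl ether shields the alcohol in the two steps before. The demand is that hydrolysis comes before the strong base of the last step, so that no ester enolate exists there, and that the fluoride step is buffered.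

32 from 31: the C3=C4 double bond of ring A is cut into two 1,1-disubstituted alkenes. This removes the one ring that is not made from 10 and leaves an acyclic tertiary sulfonamide with the acetate arm on one alkene and the propionate arm on the other, so the order of the arms is fixed by construction. The demand is a ring-closing metathesis to a tetrasubstituted olefin flanked by two branched carbons.

31 from 30, and 30 from 29: the N–S and O–Si bonds. The sulfonyl group goes on last because the nitrogen has to be a basic amine in the step before. The gain is an amino alcohol as the precursor; the demand is sulfonylation of a hindered secondary amine, made chemoselective by silylating oxygen first.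

29 from 24, 27 and 28: the N–C2 and C2–C3 bonds of the future ring A. One three-component union sets the CH2OH carbon, the nitrogen link and the acetate-bearing alkene. The gain is that the left half of ring A comes from two small pieces. The demand is that the iminium carbon is taken by the alkenyl group inside the boronate and not by the free C5 of ring D.

24 from 23, and 23 from 17 and 22: the bond between the CH2 on C2 of ring B and the nitrogen-bearing carbon. The cut uses the native polarity of a pyrrolylmethylamine (electrophilic CH2 through the azafulvene) against a nitronate, and the nitro group becomes the nitrogen of ring A. The gain is the tripyrrane 17 and the small piece 22, which already holds the second alkene and the propionate arm. The demand is C-alkylation at the α-carbon of an allylic nitronate and a nitro reduction that spares the alkene.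

17 from 15: two bridge C=O groups and the amide C=O are taken back from CH2. All three carbons on C2 of rings B, C and D sit at the acyl level in 15, so one reduction sets both bridges and the aminomethyl handle; the amide carbon of ring B ends as the CH2 that joins ring B to ring A. The demand is chemoselectivity against six methyl esters.

15 from 13 and 11, 13 from 10 and 11, and 11 from 10: the bonds between C5 of one ring and the acyl carbon on C2 of the next. The whole tripyrrane then comes from one monomer, the head-to-tail order follows from which carbon is nucleophilic and which is acyl, the ketone bridges resist acid, and ring D needs no blocking group because its own acyl group tames its free C5. The demand is one acylation per step and no more, which the cationic acyl donor 11 is meant to secure.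

10 from 5 and 8, 5 from 4, 4 from 1 and 2, 8 from 6 and 7: the C2–C3 and C4–C5 bonds of the pyrrole and the C3–C4 bond behind them. The cut puts the acetate arm (from 1) next to the carboxamide carbon and the propionate arm (from 2) next to the free α-carbon. The gain is four commercial esters; the demand is that regiocontrol rests entirely on which partner carries the nitro group.

22 from 21, 21 from 18 and 19, 27 from 26, 26 from 25: one C–C and one C–N bond for 22, one C–B bond for 27. Both alkenes of the metathesis are bought as 1,1-disubstituted or cumulated double bonds and are never made by olefination on the sensitive tripyrrane. The demand is substitution without allylic shift for 22 and boron on the internal carbon for 27.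

## Other disconnections considered

Alternative 1: The cut runs through the central bridge: both bonds to the carbon between rings B and C are broken, leaving the A–B half as the α-iodide A1 (ring B N-Boc, ring A benzyl ester) and the C–D half as the α-free dipyrromethane A2 (ring D tert-butyl ester). Forward, zerovalent palladium would insert into the C–I bond of A1, carbonylation would give an acylpalladium species, and this would acylate the free α-carbon of A2 to give the oxobilane A3.
- In its favour: two halves of equal size from one monomer, and a ketone bridge that deactivates rings B and C so the CH2 bridges do not scramble in acid. On convergence and on robustness of intermediates it is the better plan.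
- Against it here: an α-iodopyrrole without an acceptor group is barely stable even as its N-Boc derivative, and carbonylative acylation of a pyrrole C–H has far less precedent than the acylation used in steps 6 and 7. A3 still needs reduction of the ketone, conversion of the ring A benzyl ester to CH2OH beside eight methyl esters, and decarboxylation of ring D, which calls for acid.
- Comparison: the hydroxymethyl pyrrole and the free end of ring D would meet outside strong base, which the chosen plan avoids by keeping ring A as a pyrroline to the end. Both plans rest on one transition-metal step of limited precedent. The step count to the bilane skeleton would probably be lower, but the end game longer and less safe.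

Alternative 2: The cut opens all four rings at their N–C(α) bonds, back to the acyclic chain A4 with seven ketones and a terminal aldehyde (the future formyl carbon carried as an acetal). Forward, a fourfold Paal–Knorr condensation with a simple nitrogen source would close rings A to D at once and give, after unmasking, the formylbilane A5.
- In its favour: no pyrrole–pyrrole coupling, no metal, and A5 is two basic steps from 35 (hydride reduction of the aldehyde, saponification). That end game is the equal of the chosen one in safety and shorter by one step.
- Against it here: A4 holds three 1,3-diketone units between its 1,4-pairs, so each ketone can also condense in the 1,3 sense (enaminones) or close in the wrong register. The acid and heat of the condensation act on a product with a formyl group and a free α-carbon, the pair that self-condenses to dipyrrins. A4 is also a mixture of many stereoisomers that is hard to purify.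
- Comparison: A4 cannot use the identity of the four rings, which the chosen plan exploits by building 13 and 15 from one monomer. Its assembly by iterated acylation would take about as many steps as the route to 15, so the step economy is equal at best.

Alternative 3: The cut removes ring B: its two N–C(α) bonds and its C(α)–C(β) bond on the propionate side, leaving the ring A enone A7 and the rings C–D acylsilane A6. Forward, under nucleophilic catalysis A6 would add as an acyl anion to the β-carbon of A7, and a nitrogen source would close the resulting 1,4-diketone to ring B in the same pot, giving the bilane A8.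
- In its favour: a convergent 1 + 2 union with ring B formed between the partners, regiochemistry fixed by the partners, and no tetrasubstituted olefin metathesis. On convergence and on precedent for the ring-forming event it is the better plan.
- Against it here: both partners carry a carbonyl one carbon away from a pyrrole α-carbon, units that enolise and fragment through azafulvenes, and the enone carries a substituent on both its α-carbon and its β-carbon, which makes it a poor acceptor for acyl anion addition.
- Comparison: A8 has the same ester end groups as A3 and so the same acid-dependent end game, in which ring A becomes a hydroxymethyl pyrrole before the medium is basic. The chosen plan pays with a harder ring closure and gets a safer last stage. The step counts should be similar.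

Key step: step 18

Remark on the chemistry: 35 is known to cyclise quickly near neutral pH, so it is generated and kept as its octapotassium salt in degassed alkali and the free-acid formula stands for that solution; compounds 23 to 34 are carried as stereoisomer mixtures because their stereocentres are erased in step 21.

Naming convention: each pyrrole ring is numbered so that C3 carries the acetate arm (CH2CO2Me) and C4 the propionate arm (CH2CH2CO2Me); C2 then faces ring A and C5 faces ring D.

Design note: in diene 31 the acetate-bearing alkene sits on the CH2OH side and the propionate-bearing alkene on the ring B side, as 35 requires. Compared with a plain N-tosyl amino alcohol diene, the hydroxyl is carried as a silyl ether through sulfonylation and metathesis, so that oxygen is not sulfonylated and no primary alcohol meets the ruthenium catalyst; 33 is the free alcohol.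

## Route

Step 1
Reactants: 1 methyl 3,3-dimethoxypropanoate; 2 methyl 4-nitrobutanoate
Product: 4 dimethyl 3-hydroxy-4-nitroheptanedioate (diastereomer mixture), via methyl 3-oxopropanoate 3 (not isolated)
Conditions: 1, 1 M aq. HCl, THF, 0 °C to rt; extract (CH2Cl2); then 2, Et3N (0.2 equiv), THF, 0 °C to rt
Reagents that add atoms: water, O
Why: Acid hydrolysis unmasks the aldehyde and a Henry (nitroaldol) reaction joins the nitronate carbon of 2 to the formyl carbon of 3; the two stereocentres are left uncontrolled because both become sp2 in step 4.

Step 2
Reactants: 4 dimethyl 3-hydroxy-4-nitroheptanedioate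
Product: 5 dimethyl 3-acetoxy-4-nitroheptanedioate (diastereomer mixture)
Conditions: Ac2O, cat. H2SO4, CH2Cl2, 0 °C to rt
Reagents that add atoms: acetic anhydride, CC(=O)OC(C)=O
Why: Acid-catalysed O-acetylation turns the hydroxyl into a leaving group so that base can make the nitroalkene in the flask in step 4; the acidic medium avoids early elimination.

Step 3
Reactants: 6 methyl isocyanoacetate; 7 dimethylamine
Product: 8 2-isocyano-N,N-dimethylacetamide
Conditions: 7 (2 M in MeOH, 1.5 equiv), MeOH, 0 °C to rt
Reagents that add atoms: none
Why: Aminolysis of a methyl ester activated by the α-isocyano group; the isocyanide is inert to a secondary amine at room temperature.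

Step 4
Reactants: 5 dimethyl 3-acetoxy-4-nitroheptanedioate; 8 2-isocyano-N,N-dimethylacetamide
Product: 10 methyl 3-[5-(dimethylcarbamoyl)-4-(2-methoxy-2-oxoethyl)-1H-pyrrol-3-yl]propanoate (ring monomer), via dimethyl 4-nitrohept-3-enedioate 9 (not isolated)
Conditions: DBU (2.2 equiv), THF, 0 °C to rt
Reagents that add atoms: none
Why: Barton–Zard pyrrole synthesis: DBU eliminates acetic acid from 5 to nitroalkene 9, the anion of 8 adds to its β-carbon, the nitronate closes onto the isocyanide carbon, and loss of nitrite with a hydrogen shift aromatises the ring. The aldehyde-derived carbon (acetate arm) ends next to the carboxamide carbon C2 and the nitro-derived carbon (propionate arm) next to the free C5–H, the pattern needed in every ring.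

Step 5
Reactants: 10 ring monomer
Product: 11 chloroiminium dichlorophosphate of 10 (moisture-sensitive salt, made in one batch, used crude as a dry solution in ClCH2CH2Cl under Ar)
Conditions: POCl3 (1.05 equiv), ClCH2CH2Cl, 0 °C to rt; evaporate; redissolve in ClCH2CH2Cl, Ar
Reagents that add atoms: phosphoryl chloride, O=P(Cl)(Cl)Cl
Why: Vilsmeier activation of a tertiary amide: the amide oxygen attacks phosphorus and chloride returns to carbon, giving the chloroiminium salt. The cationic salt has no nucleophilic ring carbon, so it does not condense with itself, and one batch serves as the acyl donor of steps 6 and 7.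

Step 6
Reactants: 11 chloroiminium dichlorophosphate of 10; 10 ring monomer
Product: 13 B–C pyrroketone amide (ring B C2 CONMe2; C=O between ring B C5 and ring C C2; ring C C5–H), via bridging iminium chloride 12 (not isolated)
Conditions: 11 (1.0 equiv), 10 (1.0 equiv), ClCH2CH2Cl, 60 °C; then aq. NaHCO3, 60 °C
Reagents that add atoms: water, O
Why: Vilsmeier–Haack-type acylation as used for pyrroketones: the free C5 of 10 attacks the chloroiminium carbon of 11 and the bridging iminium salt 12 is hydrolysed to the ketone. Free 10 is the only nucleophile present and the positive charge of 12 stops a third ring from adding; the new bond joins C5 of ring B to the former amide carbon on C2 of ring C, the head-to-tail order of the target.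

Step 7
Reactants: 13 B–C pyrroketone amide; 11 chloroiminium dichlorophosphate of 10
Product: 15 B–C–D bis-pyrroketone amide (ring B C2 CONMe2; C=O between ring B C5 and ring C C2 and between ring C C5 and ring D C2; ring D C5–H), via tripyrrolic iminium chloride 14 (not isolated)
Conditions: 11 (1.1 equiv), 13, ClCH2CH2Cl, 70 °C; then aq. NaHCO3, 60 °C
Reagents that add atoms: water, O
Why: The same acylation one ring further: the only unsubstituted ring carbon of 13 is C5 of ring C, which attacks 11 to give 14 and, after hydrolysis, the second ketone bridge. Ring D arrives with its C5–H free but deactivated by its own acyl group, so the chain end needs no blocking group.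

Step 8
Reactants: 15 B–C–D bis-pyrroketone amide
Product: 17 tripyrrane Mannich base (ring B C2 CH2NMe2; CH2 bridges from ring B C5 to ring C C2 and from ring C C5 to ring D C2; ring D C5–H), via amine–borane adduct 16 (not isolated)
Conditions: BH3·THF (12 equiv), THF, 0 °C to rt; MeOH; then Pd/C (palladium on carbon, cat.), MeOH, rt, Ar
Reagents that add atoms: none
Why: Borane reduction: the two pyrrolyl ketones go through O-borylated carbinols and azafulvenium ions to CH2 bridges and the tertiary amide to the dimethylaminomethyl group, both known for pyrrole carbonyl compounds and both faster than attack on aliphatic methyl esters. Adduct 16 is cleaved by palladium-catalysed methanolysis, which needs no acid.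

Step 9
Reactants: 18 methyl acetate; 19 3-bromo-2-(bromomethyl)prop-1-ene
Product: 21 methyl 4-(bromomethyl)pent-4-enoate, via lithium 1-methoxyethenolate 20 (not isolated)
Conditions: LiN(iPr)2, THF, −78 °C; then 19 (3 equiv), DMPU, −78 to −40 °C
Reagents that add atoms: none
Why: SN2 alkylation of an ester enolate by a reactive allylic bromide; the excess of 19 limits double alkylation and the low temperature limits self-condensation of the enolate.

Step 10
Reactants: 21 methyl 4-(bromomethyl)pent-4-enoate
Product: 22 methyl 4-(nitromethyl)pent-4-enoate
Conditions: NaNO2, urea, DMF, 0 °C to rt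
Reagents that add atoms: sodium nitrite, [Na+].[O-]N=O
Why: Kornblum nitration: nitrite displaces the allylic bromide through nitrogen in DMF; a short contact time limits nitrite ester formation and base-induced migration of the double bond.

Step 11
Reactants: 17 tripyrrane Mannich base; 22 methyl 4-(nitromethyl)pent-4-enoate
Product: 23 methyl 4-methylidene-5-nitro-6-(tripyrran-ring B C2-yl)hexanoate (racemic)
Conditions: 22 (3 equiv), PBu3 (0.3 equiv), MeCN, 60 °C, Ar sweep
Reagents that add atoms: none
Why: Mannich-base alkylation of a nitronate, the pyrrole counterpart of the gramine reaction: 22 protonates the dimethylamino group, loss of dimethylamine (relayed by the phosphine) gives the azafulvene of ring B, and the nitronate adds through its α-carbon to the exocyclic CH2. The excess of anionic nucleophile is meant to outrun capture of the azafulvene by the free C5 of ring D; the new stereocentre forms as a racemate and is erased in step 21.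

Step 12
Reactants: 23 nitro tripyrrane
Product: 24 methyl 5-amino-4-methylidene-6-(tripyrran-ring B C2-yl)hexanoate (racemic)
Conditions: Zn dust, AcOH, THF, 0 °C to rt, Ar
Reagents that add atoms: none
Why: Dissolving-metal reduction of a secondary nitroalkane to the primary amine; fast protonation in AcOH outruns loss of nitrite from the allylic position, and zinc leaves the 1,1-disubstituted alkene and the esters alone.

Step 13
Reactants: 25 methyl buta-2,3-dienoate
Product: 26 methyl 3-(4,4,5,5-tetramethyl-1,3,2-dioxaborolan-2-yl)but-3-enoate
Conditions: B2pin2 (1.1 equiv), CuCl (5 mol %), PPh3 (6 mol %), KOtBu (10 mol %), MeOH (2 equiv), THF, 0 °C to rt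
Reagents that add atoms: bis(pinacolato)diboron, CC1(C)OB(OC1(C)C)B1OC(C)(C)C(C)(C)O1
Why: Copper-catalysed borylcupration of an allenoate: the Cu–B bond adds across the electron-poor 2,3-double bond with boron on the central carbon, and methanol protonates the copper enolate at C2, which leaves the terminal double bond as a 1-substituted vinylboronate.

Step 14
Reactants: 26 pinacol boronate
Product: 27 (4-methoxy-4-oxobut-1-en-2-yl)boronic acid
Conditions: NaIO4, NH4OAc, acetone–H2O, rt
Reagents that add atoms: water, O
Why: Periodate cuts the pinacol released in the hydrolysis equilibrium and so drives the boronate to the free boronic acid, the form that reacts in step 15; the alkene and ester are inert to periodate.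

Step 15
Reactants: 24 amine; 27 boronic acid; 28 glycolaldehyde (used as its crystalline dimer)
Product: 29 N-(1-hydroxy-5-methoxy-3-methylidene-5-oxopentan-2-yl) derivative of 24 (amino alcohol; diastereomer mixture)
Conditions: 28 (1.2 equiv as monomer), 27 (1.5 equiv), CH2Cl2–EtOH (3:1), 4 Å molecular sieves, rt, Ar, dark
Reagents that add atoms: none
Why: Petasis borono-Mannich reaction: 24 and 28 condense to an α-hydroxy iminium ion, the hydroxyl binds 27 as a boronate and the alkenyl group migrates within this complex to the iminium carbon, so the C–N and C–C bonds form in one operation and the double bond keeps its place. The new stereocentre is set without control, which does not matter since both centres are erased in step 21; the branched primary amine stops at monoalkylation.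

Step 16
Reactants: 29 amino alcohol
Product: 30 O-tert-butyldimethylsilyl ether of 29 (diastereomer mixture)
Conditions: TBSCl, imidazole, CH2Cl2, 0 °C to rt
Reagents that add atoms: tert-butyldimethylsilyl chloride, CC(C)(C)[Si](C)(C)Cl
Why: Selective O-silylation of the primary alcohol; the hindered secondary amine is not silylated, and the silyl ether prevents O-sulfonylation in step 17 and keeps a primary alcohol away from ruthenium in step 18.

Step 17
Reactants: 30 silyl ether
Product: 31 N-tosyl bis(allylic) amine (metathesis diene: N bears CH(CH2OTBS)C(=CH2)CH2CO2Me and CH(CH2-tripyrrane)C(=CH2)CH2CH2CO2Me; diastereomer mixture)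
Conditions: TsCl (3 equiv), DMAP (1.5 equiv), Et3N (4 equiv), ClCH2CH2Cl, 50 °C, Ar
Reagents that add atoms: p-toluenesulfonyl chloride, Cc1ccc(cc1)S(Cl)(=O)=O
Why: N-Sulfonylation through the N-sulfonylpyridinium salt formed from TsCl and DMAP; the amine is hindered by two branched carbons, hence the excess reagent and warming, while pyrrole NH groups are not sulfonylated without strong base.

Step 18
Reactants: 31 N-tosyl bis(allylic) amine
Product: 32 N-tosyl 3-pyrroline form of ring A on the tripyrrane (C2 CH2OTBS; C3 CH2CO2Me; C4 CH2CH2CO2Me; C5 CH2 to ring B; cis/trans mixture)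
Conditions: [RuCl2(=CH-C6H4-2-OiPr){1,3-bis(2-methylphenyl)imidazolidin-2-ylidene}] (second-generation Hoveyda-type complex, 10 mol % in two portions), toluene (0.005 M), 80 °C, Ar sparge
Reagents that add atoms: none
Why: Ring-closing olefin metathesis: the 14-electron ruthenium alkylidene freed from the chelating benzylidene adds to one 1,1-disubstituted alkene of 31, cycloreversion gives an alkylidene with two carbon substituents, and this closes onto the second alkene through a ruthenacyclobutane to release the tetrasubstituted C3=C4 olefin and Ru=CH2, ethylene being swept out by argon. The closest known reaction type is the ring closure of N-sulfonyl bis(2-substituted allyl)amines to 3,4-disubstituted N-sulfonyl 3-pyrrolines, here with a substituent on each allylic carbon as well. Ring A is the only ring closed; it is a five-membered ring formed from a 1,6-diene by joining the two internal alkene carbons, so C3 keeps the acetate arm and C4 the propionate arm. No stereocentre is created; C2 and C5 are carried as a cis/trans mixture that converges on aromatisation. The selectivity needed is ring closure over intermolecular cross-metathesis and over ruthenium hydride migration of the β,γ-unsaturated ester double bond into conjugation: high dilution, the five-membered ring size and the sulfonamide, whose planar nitrogen and bulky sulfonyl group hold both alkenyl arms on the same side, are expected to secure the first, and fresh catalyst with a short reaction time the second. The N-aryl groups of the carbene ligand are 2-methylphenyl instead of mesityl because the smaller ligand leaves room for the disubstituted alkylidene, and the hydroxyl is silylated so that no ruthenium alkoxide or hydride can form from a primary alcohol at 80 °C. The pyrrole NH groups and the methyl esters are weak ligands for ruthenium and should not interfere.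

Step 19
Reactants: 32 N-tosyl 3-pyrroline silyl ether
Product: 33 N-tosyl 3-pyrroline alcohol (C2 CH2OH; octamethyl ester; cis/trans mixture)
Conditions: TBAF, AcOH (1:1), THF, 0 °C to rt
Reagents that add atoms: none
Why: Fluoride cleavage of the silyl ether, buffered with AcOH so that the alkoxide does not attack the neighbouring acetate ester; any δ-lactone formed all the same would be reopened in step 20.

Step 20
Reactants: 33 N-tosyl 3-pyrroline alcohol
Product: 34 N-tosyl 3-pyrroline octacarboxylic acid (isolated as its octapotassium salt)
Conditions: KOH (2 M aq., excess), MeOH–THF, rt to 40 °C, Ar; lyophilise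
Reagents that add atoms: potassium hydroxide, [K+].[OH-]
Why: Saponification of the eight methyl esters; the sulfonamide, the tetrasubstituted alkene and the sp3 C2 bearing CH2OH are stable to hydroxide, and the octacarboxylate cannot undergo ester condensations in the strongly basic last step.

Step 21
Reactants: 34 N-tosyl 3-pyrroline octacarboxylic acid (octapotassium salt)
Product: 35 preuroporphyrinogen (kept as its octapotassium salt in alkali)
Conditions: KOtBu (excess), 18-crown-6, degassed DMSO, rt to 40 °C, Ar; then dilute into degassed 0.1 M aq. KOH
Reagents that add atoms: none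
Why: Base-induced 1,2-elimination of sulfinate: KOtBu in DMSO removes an allylic proton from C5 or C2 as the N–S bond breaks, giving a 2H-pyrrole that tautomerises to the aromatic 1H-pyrrole, the known way from N-sulfonyl 3-pyrrolines to pyrroles. Ring A becomes a 2-(hydroxymethyl)pyrrole only in a medium in which the hydroxymethyl group is an alkoxide that cannot ionise to the azafulvene, so it should not cyclise onto the free C5 of ring D; both stereocentres disappear.

## Compound list

1 | methyl 3,3-dimethoxypropanoate | COC(CC(=O)OC)OC | starting material
2 | methyl 4-nitrobutanoate | [O-][N+](=O)CCCC(=O)OC | starting material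
3 | methyl 3-oxopropanoate | O=CCC(=O)OC | intermediate
4 | dimethyl 3-hydroxy-4-nitroheptanedioate (diastereomer mixture) | COC(=O)CC(O)C(CCC(=O)OC)[N+](=O)[O-] | intermediate
5 | dimethyl 3-acetoxy-4-nitroheptanedioate (diastereomer mixture) | COC(=O)CC(OC(C)=O)C(CCC(=O)OC)[N+](=O)[O-] | intermediate
6 | methyl isocyanoacetate | [C-]#[N+]CC(=O)OC | starting material
7 | dimethylamine | CNC | starting material
8 | 2-isocyano-N,N-dimethylacetamide | [C-]#[N+]CC(=O)N(C)C | intermediate
9 | dimethyl 4-nitrohept-3-enedioate (E/Z mixture) | COC(=O)CC=C(CCC(=O)OC)[N+](=O)[O-] | intermediate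
10 | methyl 3-[5-(dimethylcarbamoyl)-4-(2-methoxy-2-oxoethyl)-1H-pyrrol-3-yl]propanoate (ring monomer) | CN(C)C(=O)c1[nH]cc(CCC(=O)OC)c1CC(=O)OC | intermediate
11 | chloroiminium dichlorophosphate of 10 | C[N+](C)=C(Cl)c1[nH]cc(CCC(=O)OC)c1CC(=O)OC.[O-]P(=O)(Cl)Cl | intermediate
12 | bridging iminium chloride between ring B C5 and ring C C2 | C[N+](C)=C(c1[nH]cc(CCC(=O)OC)c1CC(=O)OC)c1[nH]c(C(=O)N(C)C)c(CC(=O)OC)c1CCC(=O)OC.[Cl-] | intermediate
13 | B–C pyrroketone amide | CN(C)C(=O)c1[nH]c(C(=O)c2[nH]cc(CCC(=O)OC)c2CC(=O)OC)c(CCC(=O)OC)c1CC(=O)OC | intermediate
14 | tripyrrolic iminium chloride (iminium between ring C C5 and ring D C2) | C[N+](C)=C(c1[nH]cc(CCC(=O)OC)c1CC(=O)OC)c1[nH]c(C(=O)c2[nH]c(C(=O)N(C)C)c(CC(=O)OC)c2CCC(=O)OC)c(CC(=O)OC)c1CCC(=O)OC.[Cl-] | intermediate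
15 | B–C–D bis-pyrroketone amide | CN(C)C(=O)c1[nH]c(C(=O)c2[nH]c(C(=O)c3[nH]cc(CCC(=O)OC)c3CC(=O)OC)c(CCC(=O)OC)c2CC(=O)OC)c(CCC(=O)OC)c1CC(=O)OC | intermediate
16 | amine–borane adduct of 17 | C[N+](C)([BH3-])Cc1[nH]c(Cc2[nH]c(Cc3[nH]cc(CCC(=O)OC)c3CC(=O)OC)c(CCC(=O)OC)c2CC(=O)OC)c(CCC(=O)OC)c1CC(=O)OC | intermediate
17 | tripyrrane Mannich base (ring B C2 CH2NMe2; ring D C5–H) | CN(C)Cc1[nH]c(Cc2[nH]c(Cc3[nH]cc(CCC(=O)OC)c3CC(=O)OC)c(CCC(=O)OC)c2CC(=O)OC)c(CCC(=O)OC)c1CC(=O)OC | intermediate
18 | methyl acetate | CC(=O)OC | starting material
19 | 3-bromo-2-(bromomethyl)prop-1-ene | C=C(CBr)CBr | starting material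
20 | lithium 1-methoxyethenolate | [Li+].[O-]C(=C)OC | intermediate
21 | methyl 4-(bromomethyl)pent-4-enoate | C=C(CBr)CCC(=O)OC | intermediate
22 | methyl 4-(nitromethyl)pent-4-enoate | C=C(C[N+](=O)[O-])CCC(=O)OC | intermediate
23 | methyl 4-methylidene-5-nitro-6-(tripyrran-ring B C2-yl)hexanoate (racemic) | [O-][N+](=O)C(Cc1[nH]c(Cc2[nH]c(Cc3[nH]cc(CCC(=O)OC)c3CC(=O)OC)c(CCC(=O)OC)c2CC(=O)OC)c(CCC(=O)OC)c1CC(=O)OC)C(=C)CCC(=O)OC | intermediate
24 | methyl 5-amino-4-methylidene-6-(tripyrran-ring B C2-yl)hexanoate (racemic) | NC(Cc1[nH]c(Cc2[nH]c(Cc3[nH]cc(CCC(=O)OC)c3CC(=O)OC)c(CCC(=O)OC)c2CC(=O)OC)c(CCC(=O)OC)c1CC(=O)OC)C(=C)CCC(=O)OC | intermediate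
25 | methyl buta-2,3-dienoate | C=C=CC(=O)OC | starting material
26 | methyl 3-(4,4,5,5-tetramethyl-1,3,2-dioxaborolan-2-yl)but-3-enoate | C=C(CC(=O)OC)B1OC(C)(C)C(C)(C)O1 | intermediate
27 | (4-methoxy-4-oxobut-1-en-2-yl)boronic acid | C=C(CC(=O)OC)B(O)O | intermediate
28 | glycolaldehyde | OCC=O | starting material
29 | amino alcohol (secondary bis(allylic) amine; diastereomer mixture) | OCC(NC(Cc1[nH]c(Cc2[nH]c(Cc3[nH]cc(CCC(=O)OC)c3CC(=O)OC)c(CCC(=O)OC)c2CC(=O)OC)c(CCC(=O)OC)c1CC(=O)OC)C(=C)CCC(=O)OC)C(=C)CC(=O)OC | intermediate
30 | O-tert-butyldimethylsilyl ether of 29 (diastereomer mixture) | CC(C)(C)[Si](C)(C)OCC(NC(Cc1[nH]c(Cc2[nH]c(Cc3[nH]cc(CCC(=O)OC)c3CC(=O)OC)c(CCC(=O)OC)c2CC(=O)OC)c(CCC(=O)OC)c1CC(=O)OC)C(=C)CCC(=O)OC)C(=C)CC(=O)OC | intermediate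
31 | N-tosyl bis(allylic) amine on the α-free tripyrrane, O-silylated (metathesis diene; diastereomer mixture) | CC(C)(C)[Si](C)(C)OCC(N(S(=O)(=O)c1ccc(C)cc1)C(Cc1[nH]c(Cc2[nH]c(Cc3[nH]cc(CCC(=O)OC)c3CC(=O)OC)c(CCC(=O)OC)c2CC(=O)OC)c(CCC(=O)OC)c1CC(=O)OC)C(=C)CCC(=O)OC)C(=C)CC(=O)OC | intermediate
32 | N-tosyl 3-pyrroline form of ring A on the tripyrrane, O-silylated (cis/trans mixture) | CC(C)(C)[Si](C)(C)OCC1N(S(=O)(=O)c2ccc(C)cc2)C(Cc2[nH]c(Cc3[nH]c(Cc4[nH]cc(CCC(=O)OC)c4CC(=O)OC)c(CCC(=O)OC)c3CC(=O)OC)c(CCC(=O)OC)c2CC(=O)OC)C(CCC(=O)OC)=C1CC(=O)OC | intermediate
33 | N-tosyl 3-pyrroline alcohol, octamethyl ester (cis/trans mixture) | OCC1N(S(=O)(=O)c2ccc(C)cc2)C(Cc2[nH]c(Cc3[nH]c(Cc4[nH]cc(CCC(=O)OC)c4CC(=O)OC)c(CCC(=O)OC)c3CC(=O)OC)c(CCC(=O)OC)c2CC(=O)OC)C(CCC(=O)OC)=C1CC(=O)OC | intermediate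
34 | N-tosyl 3-pyrroline octacarboxylic acid (handled as octapotassium salt; cis/trans mixture) | OCC1N(S(=O)(=O)c2ccc(C)cc2)C(Cc2[nH]c(Cc3[nH]c(Cc4[nH]cc(CCC(=O)O)c4CC(=O)O)c(CCC(=O)O)c3CC(=O)O)c(CCC(=O)O)c2CC(=O)O)C(CCC(=O)O)=C1CC(=O)O | intermediate
35 | preuroporphyrinogen (hydroxymethylbilane; kept as octapotassium salt in alkali) | O=C(O)CCc1c[nH]c(Cc2[nH]c(Cc3[nH]c(Cc4[nH]c(CO)c(CC(=O)O)c4CCC(=O)O)c(CC(=O)O)c3CCC(=O)O)c(CC(=O)O)c2CCC(=O)O)c1CC(=O)O | target

## Step count and least certain steps

Total step count: 21. Longest linear sequence: 16 steps (1, 2, 4, 5, 6, 7, 8, 11, 12, 15, 16, 17, 18, 19, 20, 21).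

Step 18 (key step). The most likely failure is that the catalyst does not load onto either hindered 1,1-disubstituted alkene. Each sits next to a branched nitrogen-bearing carbon, and the left one also next to an ester that can chelate ruthenium, so migration of that double bond into conjugation and catalyst decay may overtake ring closure. The fallback is a relay ring-closing metathesis, which sets out from 24 and comes back at 32. Hept-6-enoyl chloride and methyl (triphenylphosphoranylidene)acetate with Et3N would give the allenoate methyl nona-2,3,8-trienoate F1. Borylcupration as in step 13, with boron delivered to the central allene carbon from the face away from the chain, would give the pinacol boronate methyl (3Z)-3-(4,4,5,5-tetramethyl-1,3,2-dioxaborolan-2-yl)nona-3,8-dienoate F2, and periodate cleavage as in step 14 the boronic acid [(3Z)-1-methoxy-1-oxonona-3,8-dien-3-yl]boronic acid F3. The Petasis reaction of 24, 28 and F3 would give the relay amino alcohol F4, silylation the relay silyl ether F5 and tosylation the relay N-tosyl triene F6. The catalyst would load on the unhindered terminal alkene of F6, expel cyclopentene and so be delivered within the molecule to the hindered alkene carbon, after which closure onto the second alkene gives 32.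

Step 11. The most likely failure is that the allylic nitronate reacts through its γ-terminus or that 22 isomerises to the conjugated nitroalkene under the amine released. At 60 °C the azafulvene may also be captured by the free C5 of ring D of a second molecule, which leads to oligomers. The fallback sets out from 17 and comes back at 23. Exchange of the dimethylamino group for sulfinate (sodium p-toluenesulfinate, AcOH, MeOH, rt) would give the stable sulfone, the ring B C2 (4-methylphenylsulfonyl)methyl tripyrrane F7. With 22 and KF/Al2O3 in CH2Cl2 at room temperature F7 would lose sulfinate only in the presence of the nitronate that traps the azafulvene. At that temperature neither isomerisation of 22 nor self-condensation is expected to compete.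

Step 8. The most likely failure is incomplete reduction of the amide under conditions mild enough to spare six methyl esters, or, when the reaction is forced, partial reduction of esters. The fallback sets out from 15 and comes back at 17. Borane would be used only for the two ketones (0 °C, small excess), giving the tripyrrane amide F8 (ring B C2 CONMe2, both bridges CH2). The amide would then be reduced by zinc-catalysed hydrosilylation (Zn(OAc)2, (EtO)3SiH, THF, 40 °C), which leaves esters untouched and gives 17 without an amine–borane stage.

Step 17. The most likely failure is that the secondary amine of 30, flanked by two branched carbons, is sulfonylated too slowly, so that prolonged heating leads to loss of the silyl group and decomposition. The fallback sets out from 30 and comes back at 35. Methanesulfonyl chloride with Et3N at −20 °C generates sulfene, a small planar electrophile that adds the N–H even of hindered amines, giving the N-mesyl diene F9. The same metathesis would give the N-mesyl pyrroline silyl ether F10, buffered fluoride the N-mesyl pyrroline alcohol F11 and saponification the N-mesyl octacarboxylic acid F12. From F12, KOtBu in DMSO would expel methanesulfinate to give 35.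

Step 21. The most likely failure is that the elimination stalls, because the substrate is a polyanion once carboxylates, alkoxide and pyrrole nitrogens are deprotonated (low solubility in DMSO, charge repulsion towards the base). The alkoxide at C2 may also fragment with loss of formaldehyde in competition with tautomerisation. The fallback sets out from 33 and comes back at 35. The elimination would be run on the neutral octamethyl ester, where the acetate arm on C3 makes the ring protons vinylogously acidic (DBU, MeCN, rt to 50 °C, Ar), to give hydroxymethylbilane octamethyl ester F13. Aqueous KOH–MeOH would be added to the same flask without work-up, so that F13 is saponified to 35 without leaving base.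

## Further compounds

F1 | step 18 | methyl nona-2,3,8-trienoate | C=CCCCC=C=CC(=O)OC
F2 | step 18 | methyl (3Z)-3-(4,4,5,5-tetramethyl-1,3,2-dioxaborolan-2-yl)nona-3,8-dienoate | C=CCCC/C=C(\CC(=O)OC)B1OC(C)(C)C(C)(C)O1
F3 | step 18 | [(3Z)-1-methoxy-1-oxonona-3,8-dien-3-yl]boronic acid | C=CCCC/C=C(\CC(=O)OC)B(O)O
F4 | step 18 | relay amino alcohol (diastereomer mixture) | OCC(NC(Cc1[nH]c(Cc2[nH]c(Cc3[nH]cc(CCC(=O)OC)c3CC(=O)OC)c(CCC(=O)OC)c2CC(=O)OC)c(CCC(=O)OC)c1CC(=O)OC)C(=C)CCC(=O)OC)/C(CC(=O)OC)=C/CCCC=C
F5 | step 18 | relay silyl ether (diastereomer mixture) | CC(C)(C)[Si](C)(C)OCC(NC(Cc1[nH]c(Cc2[nH]c(Cc3[nH]cc(CCC(=O)OC)c3CC(=O)OC)c(CCC(=O)OC)c2CC(=O)OC)c(CCC(=O)OC)c1CC(=O)OC)C(=C)CCC(=O)OC)/C(CC(=O)OC)=C/CCCC=C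
F6 | step 18 | relay N-tosyl triene (diastereomer mixture) | CC(C)(C)[Si](C)(C)OCC(N(S(=O)(=O)c1ccc(C)cc1)C(Cc1[nH]c(Cc2[nH]c(Cc3[nH]cc(CCC(=O)OC)c3CC(=O)OC)c(CCC(=O)OC)c2CC(=O)OC)c(CCC(=O)OC)c1CC(=O)OC)C(=C)CCC(=O)OC)/C(CC(=O)OC)=C/CCCC=C
F7 | step 11 | ring B C2 (4-methylphenylsulfonyl)methyl tripyrrane | Cc1ccc(cc1)S(=O)(=O)Cc1[nH]c(Cc2[nH]c(Cc3[nH]cc(CCC(=O)OC)c3CC(=O)OC)c(CCC(=O)OC)c2CC(=O)OC)c(CCC(=O)OC)c1CC(=O)OC
F8 | step 8 | tripyrrane amide (ring B C2 CONMe2; CH2 bridges; ring D C5–H) | CN(C)C(=O)c1[nH]c(Cc2[nH]c(Cc3[nH]cc(CCC(=O)OC)c3CC(=O)OC)c(CCC(=O)OC)c2CC(=O)OC)c(CCC(=O)OC)c1CC(=O)OC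
F9 | step 17 | N-mesyl diene, O-silylated (diastereomer mixture) | CC(C)(C)[Si](C)(C)OCC(N(S(C)(=O)=O)C(Cc1[nH]c(Cc2[nH]c(Cc3[nH]cc(CCC(=O)OC)c3CC(=O)OC)c(CCC(=O)OC)c2CC(=O)OC)c(CCC(=O)OC)c1CC(=O)OC)C(=C)CCC(=O)OC)C(=C)CC(=O)OC
F10 | step 17 | N-mesyl pyrroline silyl ether (cis/trans mixture) | CC(C)(C)[Si](C)(C)OCC1N(S(C)(=O)=O)C(Cc2[nH]c(Cc3[nH]c(Cc4[nH]cc(CCC(=O)OC)c4CC(=O)OC)c(CCC(=O)OC)c3CC(=O)OC)c(CCC(=O)OC)c2CC(=O)OC)C(CCC(=O)OC)=C1CC(=O)OC
F11 | step 17 | N-mesyl pyrroline alcohol, octamethyl ester (cis/trans mixture) | OCC1N(S(C)(=O)=O)C(Cc2[nH]c(Cc3[nH]c(Cc4[nH]cc(CCC(=O)OC)c4CC(=O)OC)c(CCC(=O)OC)c3CC(=O)OC)c(CCC(=O)OC)c2CC(=O)OC)C(CCC(=O)OC)=C1CC(=O)OC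
F12 | step 17 | N-mesyl octacarboxylic acid (cis/trans mixture) | OCC1N(S(C)(=O)=O)C(Cc2[nH]c(Cc3[nH]c(Cc4[nH]cc(CCC(=O)O)c4CC(=O)O)c(CCC(=O)O)c3CC(=O)O)c(CCC(=O)O)c2CC(=O)O)C(CCC(=O)O)=C1CC(=O)O
F13 | step 21 | hydroxymethylbilane octamethyl ester | OCc1[nH]c(Cc2[nH]c(Cc3[nH]c(Cc4[nH]cc(CCC(=O)OC)c4CC(=O)OC)c(CCC(=O)OC)c3CC(=O)OC)c(CCC(=O)OC)c2CC(=O)OC)c(CCC(=O)OC)c1CC(=O)OC
A1 | alternative 1 | ring A–B α-iodo dipyrromethane (ring A benzyl ester; ring B N-Boc) | O=C(OCc1ccccc1)c1[nH]c(Cc2n(C(=O)OC(C)(C)C)c(I)c(CCC(=O)OC)c2CC(=O)OC)c(CCC(=O)OC)c1CC(=O)OC
A2 | alternative 1 | ring C–D α-free dipyrromethane (ring D tert-butyl ester) | COC(=O)Cc1c[nH]c(Cc2[nH]c(C(=O)OC(C)(C)C)c(CCC(=O)OC)c2CC(=O)OC)c1CCC(=O)OC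
A3 | alternative 1 | oxobilane with the ketone at the B–C bridge | O=C(OCc1ccccc1)c1[nH]c(Cc2n(C(=O)OC(C)(C)C)c(C(=O)c3[nH]c(Cc4[nH]c(C(=O)OC(C)(C)C)c(CCC(=O)OC)c4CC(=O)OC)c(CCC(=O)OC)c3CC(=O)OC)c(CCC(=O)OC)c2CC(=O)OC)c(CCC(=O)OC)c1CC(=O)OC
A4 | alternative 2 | linear heptaketo aldehyde chain with acetal terminus (stereoisomer mixture) | COC(OC)C(=O)C(CC(=O)OC)C(CCC(=O)OC)C(=O)CC(=O)C(CC(=O)OC)C(CCC(=O)OC)C(=O)CC(=O)C(CC(=O)OC)C(CCC(=O)OC)C(=O)CC(=O)C(CC(=O)OC)C(CCC(=O)OC)C=O
A5 | alternative 2 | formylbilane octamethyl ester with free α-CH on ring D | O=Cc1[nH]c(Cc2[nH]c(Cc3[nH]c(Cc4[nH]cc(CCC(=O)OC)c4CC(=O)OC)c(CCC(=O)OC)c3CC(=O)OC)c(CCC(=O)OC)c2CC(=O)OC)c(CCC(=O)OC)c1CC(=O)OC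
A6 | alternative 3 | rings C–D acylsilane (ring D tert-butyl ester) | C[Si](C)(C)C(=O)Cc1[nH]c(Cc2[nH]c(C(=O)OC(C)(C)C)c(CCC(=O)OC)c2CC(=O)OC)c(CCC(=O)OC)c1CC(=O)OC
A7 | alternative 3 | ring A enone (ring A benzyl ester; E alkene) | O=C(OCc1ccccc1)c1[nH]c(CC(=O)/C(CC(=O)OC)=C/CCC(=O)OC)c(CCC(=O)OC)c1CC(=O)OC
A8 | alternative 3 | bilane octamethyl ester with benzyl ester on ring A and tert-butyl ester on ring D | O=C(OCc1ccccc1)c1[nH]c(Cc2[nH]c(Cc3[nH]c(Cc4[nH]c(C(=O)OC(C)(C)C)c(CCC(=O)OC)c4CC(=O)OC)c(CCC(=O)OC)c3CC(=O)OC)c(CCC(=O)OC)c2CC(=O)OC)c(CCC(=O)OC)c1CC(=O)OC
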